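**Plan**

1. Retrosynthetic cuts, in order: the two acetates and the benzyl ether (end game); the aryl ether bond O1–C7a of the dihydrofuran ring; C2–C3 (aldol); C3–C3a (Negishi); C3a–I.
2. Forward: ring A comes from methyl dihydroferulate. Its phenolic OH sits on C7a, between C7–OMe and the free C3a and para to the C5 chain; it first directs iodination to C3a and is then turned into the C7a triflate.
3. The acetic acid unit is joined at C3a, and ring B (O-benzylvanillin) is joined by a syn aldol that makes C2–C3. The dihydrofuran, the only ring formed, is closed last by O1–C7a coupling.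
4. Enabling feature: the C2 oxygen is two carbons (C2, C3) from C3a, so it reaches the neighbouring C7a in a five-membered closure. Bonding it to the arene carbon, not to the ionisable p-alkoxybenzylic C2, leaves both stereocentres untouched.
5. Stereochemistry: C2 (S) and C3 (R) both come from the (S)-4-benzyl-oxazolidinone boron aldol (syn adduct, which becomes the trans ring on closure with retention). No later step breaks a bond at either centre.

Key step: step 9

Remark: the boron enolate of the arylacetyl imide is assumed to react with the facial sense known for the propionyl imide (Evans syn).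

**Route**

Step 1
Reactants: 1 methyl 3-(4-hydroxy-3-methoxyphenyl)propanoate
Product: 2 methyl 3-(4-hydroxy-3-iodo-5-methoxyphenyl)propanoate
Conditions: NIS (1.05 equiv), TsOH·H2O (0.1 equiv), MeCN, 0 °C to rt
Reagents that add atoms: N-iodosuccinimide, O=C1CCC(=O)N1I
Why: Electrophilic aromatic iodination is steered by the free phenol to its only open ortho position (para carries the chain, the other ortho the methoxy group), which is the future C3a.

Step 2
Reactants: 2 methyl 3-(4-hydroxy-3-iodo-5-methoxyphenyl)propanoate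
Product: 3 methyl 3-[3-iodo-5-methoxy-4-(trifluoromethanesulfonyloxy)phenyl]propanoate
Conditions: Tf2O (1.2 equiv), pyridine, CH2Cl2, 0 °C
Reagents that add atoms: trifluoromethanesulfonic anhydride, O=S(=O)(OS(=O)(=O)C(F)(F)F)C(F)(F)F
Why: O-Sulfonylation of the phenol (triflation) turns the C7a oxygen into a leaving group for palladium, while the C–I bond stays the more reactive site.

Step 3
Reactants: 3 methyl 3-[3-iodo-5-methoxy-4-(trifluoromethanesulfonyloxy)phenyl]propanoate; 4 (2-tert-butoxy-2-oxoethyl)zinc bromide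
Product: 5 methyl 3-[3-(2-tert-butoxy-2-oxoethyl)-5-methoxy-4-(trifluoromethanesulfonyloxy)phenyl]propanoate
Conditions: Pd2(dba)3 (2 mol %), XPhos (8 mol %), 4 (1.5 equiv, 0.5 M in Et2O), THF, rt to 45 °C
Reagents that add atoms: none
Why: Negishi coupling of a Reformatsky reagent (arylation of a zinc ester enolate) should occur at C–I only, because an aryl iodide adds to zerovalent palladium much faster than the neighbouring triflate, and the zinc reagent tolerates the methyl ester.

Step 4
Reactants: 5 methyl 3-[3-(2-tert-butoxy-2-oxoethyl)-5-methoxy-4-(trifluoromethanesulfonyloxy)phenyl]propanoate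
Product: 6 2-[3-methoxy-5-(3-methoxy-3-oxopropyl)-2-(trifluoromethanesulfonyloxy)phenyl]acetic acid
Conditions: CF3CO2H/CH2Cl2 (1:3), rt
Reagents that add atoms: none
Why: Acidolysis of the tert-butyl ester (loss of isobutene) frees the acid without touching the methyl ester or the aryl triflate.

Step 5
Reactants: 6 2-[3-methoxy-5-(3-methoxy-3-oxopropyl)-2-(trifluoromethanesulfonyloxy)phenyl]acetic acid; 7 (S)-4-benzyl-1,3-oxazolidin-2-one
Product: 9 methyl 3-[3-{2-[(4S)-4-benzyl-2-oxo-1,3-oxazolidin-3-yl]-2-oxoethyl}-5-methoxy-4-(trifluoromethanesulfonyloxy)phenyl]propanoate, via mixed pivalic anhydride 8 (not isolated)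
Conditions: PivCl, Et3N, THF, −20 °C; then LiCl, 7, −20 °C to rt
Reagents that add atoms: pivaloyl chloride, CC(C)(C)C(=O)Cl (its atoms stay in 8 only and are absent from 9)
Why: N-Acylation of the oxazolidinone through the mixed pivalic anhydride under LiCl/Et3N activation is the standard mild way to arylacetyl imides and needs no strong base that could attack the triflate.

Step 6
Reactants: 9 methyl 3-[3-{2-[(4S)-4-benzyl-2-oxo-1,3-oxazolidin-3-yl]-2-oxoethyl}-5-methoxy-4-(trifluoromethanesulfonyloxy)phenyl]propanoate; 10 4-(benzyloxy)-3-methoxybenzaldehyde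
Product: 13 methyl 3-[3-{(1S,2S)-1-[(4S)-4-benzyl-2-oxo-1,3-oxazolidine-3-carbonyl]-2-[4-(benzyloxy)-3-methoxyphenyl]-2-hydroxyethyl}-5-methoxy-4-(trifluoromethanesulfonyloxy)phenyl]propanoate (Evans syn aldol adduct), via Z dibutylboron enolate 11 (not isolated), via dibutylboron aldolate 12 (not isolated)
Conditions: Bu2BOTf (1.2 equiv), iPr2NEt (1.4 equiv), CH2Cl2, 0 °C; then 10, −78 to 0 °C; then pH 7 buffer, MeOH, 30% H2O2, 0 °C
Reagents that add atoms: dibutylboron triflate, CCCCB(CCCC)OS(=O)(=O)C(F)(F)F (boron stays in 11 and 12 only and is absent from 13)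
Why: Evans syn aldol reaction, in which soft enolisation gives the Z boron enolate and this adds to the aldehyde through a Zimmerman–Traxler chair on the enolate face away from the benzyl group of the auxiliary, setting both future ring stereocentres (carbinol carbon S, aryl-bearing carbon S in the adduct) as the syn pair.

Step 7
Reactants: 13 methyl 3-[3-{(1S,2S)-1-[(4S)-4-benzyl-2-oxo-1,3-oxazolidine-3-carbonyl]-2-[4-(benzyloxy)-3-methoxyphenyl]-2-hydroxyethyl}-5-methoxy-4-(trifluoromethanesulfonyloxy)phenyl]propanoate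
Product: 14 2-{(1S,2R)-1-[4-(benzyloxy)-3-methoxyphenyl]-1,3-dihydroxypropan-2-yl}-4-(3-hydroxypropyl)-6-methoxyphenyl trifluoromethanesulfonate
Conditions: LiBH4 (5 equiv), MeOH (5 equiv), THF, 0 °C to rt
Reagents that add atoms: none
Why: Hydride reduction with LiBH4 cleaves the imide reductively to the primary alcohol, releases the auxiliary and reduces the methyl ester in the same flask under non-enolising conditions, so neither stereocentre is touched (the descriptor of the aryl-bearing carbon changes from S to R by priority only).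

Step 8
Reactants: 14 2-{(1S,2R)-1-[4-(benzyloxy)-3-methoxyphenyl]-1,3-dihydroxypropan-2-yl}-4-(3-hydroxypropyl)-6-methoxyphenyl trifluoromethanesulfonate
Product: 15 2-{(1S,2R)-1-[4-(benzyloxy)-3-methoxyphenyl]-3-(tert-butyldimethylsilyloxy)-1-hydroxypropan-2-yl}-4-[3-(tert-butyldimethylsilyloxy)propyl]-6-methoxyphenyl trifluoromethanesulfonate
Conditions: TBSCl (2.2 equiv), imidazole (4.4 equiv), CH2Cl2, 0 °C
Reagents that add atoms: tert-butyldimethylsilyl chloride, CC(C)(C)[Si](C)(C)Cl
Why: Silylation with TBSCl/imidazole is selective for the two primary hydroxyls over the hindered secondary benzylic one, which must stay free as the nucleophile of the ring closure (a free primary hydroxyl on the C3 arm would close a five-membered ring of its own).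

Step 9
Reactants: 15 2-{(1S,2R)-1-[4-(benzyloxy)-3-methoxyphenyl]-3-(tert-butyldimethylsilyloxy)-1-hydroxypropan-2-yl}-4-[3-(tert-butyldimethylsilyloxy)propyl]-6-methoxyphenyl trifluoromethanesulfonate
Product: 16 (2S,3R)-2-[4-(benzyloxy)-3-methoxyphenyl]-3-[(tert-butyldimethylsilyloxy)methyl]-5-[3-(tert-butyldimethylsilyloxy)propyl]-7-methoxy-2,3-dihydro-1-benzofuran
Conditions: Pd2(dba)3 (2.5 mol %), tBuXPhos (6 mol %), K3PO4 (2 equiv), toluene (degassed), 80 °C
Reagents that add atoms: none
Why: Oxidative addition of the C7a–OTf bond to zerovalent palladium carrying the bulky biaryl phosphine, exchange of triflate for the C2 alkoxide under K3PO4 and C–O reductive elimination from the resulting six-membered aryl palladium alkoxide (Pd bound to C7a and O1) form the O1–C7a bond. The closest known reaction type is the intramolecular Buchwald–Hartwig etherification of aryl halides and sulfonates by secondary alcohols. The dihydrofuran ring (O1, C2, C3, C3a, C7a) closes in a five-membered exo mode, O1 attacking the ring carbon C7a while the departing triflate lies outside the new ring. No stereocentre is created: no bond to C2 or C3 is broken, so the syn (1S,2R) array of 15 is carried with retention into the trans (2S,3R) ring, the substrate being the only controlling element. The step needs chemoselectivity for the secondary hydroxyl (the two primary ones are silylated and the phenol is benzylated), a single electrophilic site (one sulfonate, no halide left) and reductive elimination faster than β-hydride elimination of the benzylic alkoxide, which the di-tert-butyl biaryl phosphine and the strain-free five-ring closure should secure.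

Step 10
Reactants: 16 (2S,3R)-2-[4-(benzyloxy)-3-methoxyphenyl]-3-[(tert-butyldimethylsilyloxy)methyl]-5-[3-(tert-butyldimethylsilyloxy)propyl]-7-methoxy-2,3-dihydro-1-benzofuran
Product: 18 3-{(2S,3R)-3-(acetoxymethyl)-2-[4-(benzyloxy)-3-methoxyphenyl]-7-methoxy-2,3-dihydro-1-benzofuran-5-yl}propyl acetate, via diol 17 (not isolated)
Conditions: Bu4NF (2.2 equiv), THF, 0 °C to rt; then Ac2O (6 equiv), DMAP (0.2 equiv), rt
Reagents that add atoms: acetic anhydride, CC(=O)OC(C)=O
Why: Fluoride cleaves both primary silyl ethers and the liberated diol is acetylated in the same flask (desilylation followed by DMAP-catalysed acylation), the benzyl ether and the cyclic ether being inert.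

Step 11
Reactants: 18 3-{(2S,3R)-3-(acetoxymethyl)-2-[4-(benzyloxy)-3-methoxyphenyl]-7-methoxy-2,3-dihydro-1-benzofuran-5-yl}propyl acetate
Product: 19 3-[(2S,3R)-3-(acetoxymethyl)-2-(4-hydroxy-3-methoxyphenyl)-7-methoxy-2,3-dihydro-1-benzofuran-5-yl]propyl acetate
Conditions: H2 (1 atm), 10% Pd/C, EtOAc, rt
Reagents that add atoms: none
Why: Hydrogenolysis of the benzyl aryl ether over Pd/C frees the phenol; the acetates are inert and the cyclic benzylic C2–O1 bond is cleaved far more slowly, so it should survive if the reaction is stopped at full conversion.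

**Compound list**

1 | methyl 3-(4-hydroxy-3-methoxyphenyl)propanoate (methyl dihydroferulate) | COC(=O)CCc1ccc(O)c(OC)c1 | starting material
2 | methyl 3-(4-hydroxy-3-iodo-5-methoxyphenyl)propanoate | COC(=O)CCc1cc(I)c(O)c(OC)c1 | intermediate
3 | methyl 3-[3-iodo-5-methoxy-4-(trifluoromethanesulfonyloxy)phenyl]propanoate | COC(=O)CCc1cc(I)c(OS(=O)(=O)C(F)(F)F)c(OC)c1 | intermediate
4 | (2-tert-butoxy-2-oxoethyl)zinc bromide (Reformatsky reagent of tert-butyl bromoacetate) | CC(C)(C)OC(=O)C[Zn]Br | starting material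
5 | methyl 3-[3-(2-tert-butoxy-2-oxoethyl)-5-methoxy-4-(trifluoromethanesulfonyloxy)phenyl]propanoate | COC(=O)CCc1cc(CC(=O)OC(C)(C)C)c(OS(=O)(=O)C(F)(F)F)c(OC)c1 | intermediate
6 | 2-[3-methoxy-5-(3-methoxy-3-oxopropyl)-2-(trifluoromethanesulfonyloxy)phenyl]acetic acid | COC(=O)CCc1cc(CC(=O)O)c(OS(=O)(=O)C(F)(F)F)c(OC)c1 | intermediate
7 | (S)-4-benzyl-1,3-oxazolidin-2-one | O=C1N[C@@H](Cc2ccccc2)CO1 | starting material
8 | mixed anhydride of acid 6 and pivalic acid (not isolated) | COC(=O)CCc1cc(CC(=O)OC(=O)C(C)(C)C)c(OS(=O)(=O)C(F)(F)F)c(OC)c1 | intermediate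
9 | methyl 3-[3-{2-[(4S)-4-benzyl-2-oxo-1,3-oxazolidin-3-yl]-2-oxoethyl}-5-methoxy-4-(trifluoromethanesulfonyloxy)phenyl]propanoate | COC(=O)CCc1cc(CC(=O)N2C(=O)OC[C@@H]2Cc2ccccc2)c(OS(=O)(=O)C(F)(F)F)c(OC)c1 | intermediate
10 | 4-(benzyloxy)-3-methoxybenzaldehyde (O-benzylvanillin) | COc1cc(C=O)ccc1OCc1ccccc1 | starting material
11 | Z dibutylboron enolate of imide 9 (O–B cis to ring A; not isolated) | CCCCB(CCCC)O/C(=C\c1cc(CCC(=O)OC)cc(OC)c1OS(=O)(=O)C(F)(F)F)N1C(=O)OC[C@@H]1Cc1ccccc1 | intermediate
12 | O-dibutylboryl aldolate of 13 (not isolated) | COc1cc([C@@H](OB(CCCC)CCCC)[C@H](c2cc(CCC(=O)OC)cc(OC)c2OS(=O)(=O)C(F)(F)F)C(=O)N2C(=O)OC[C@@H]2Cc2ccccc2)ccc1OCc1ccccc1 | intermediate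
13 | methyl 3-[3-{(1S,2S)-1-[(4S)-4-benzyl-2-oxo-1,3-oxazolidine-3-carbonyl]-2-[4-(benzyloxy)-3-methoxyphenyl]-2-hydroxyethyl}-5-methoxy-4-(trifluoromethanesulfonyloxy)phenyl]propanoate (syn aldol adduct) | COc1cc([C@@H](O)[C@H](c2cc(CCC(=O)OC)cc(OC)c2OS(=O)(=O)C(F)(F)F)C(=O)N2C(=O)OC[C@@H]2Cc2ccccc2)ccc1OCc1ccccc1 | intermediate
14 | 2-{(1S,2R)-1-[4-(benzyloxy)-3-methoxyphenyl]-1,3-dihydroxypropan-2-yl}-4-(3-hydroxypropyl)-6-methoxyphenyl trifluoromethanesulfonate | COc1cc([C@@H](O)[C@H](c2cc(CCCO)cc(OC)c2OS(=O)(=O)C(F)(F)F)CO)ccc1OCc1ccccc1 | intermediate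
15 | 2-{(1S,2R)-1-[4-(benzyloxy)-3-methoxyphenyl]-3-(tert-butyldimethylsilyloxy)-1-hydroxypropan-2-yl}-4-[3-(tert-butyldimethylsilyloxy)propyl]-6-methoxyphenyl trifluoromethanesulfonate | COc1cc([C@@H](O)[C@H](c2cc(CCCO[Si](C)(C)C(C)(C)C)cc(OC)c2OS(=O)(=O)C(F)(F)F)CO[Si](C)(C)C(C)(C)C)ccc1OCc1ccccc1 | intermediate
16 | (2S,3R)-2-[4-(benzyloxy)-3-methoxyphenyl]-3-[(tert-butyldimethylsilyloxy)methyl]-5-[3-(tert-butyldimethylsilyloxy)propyl]-7-methoxy-2,3-dihydro-1-benzofuran (trans) | COc1cc([C@H]2Oc3c(OC)cc(CCCO[Si](C)(C)C(C)(C)C)cc3[C@@H]2CO[Si](C)(C)C(C)(C)C)ccc1OCc1ccccc1 | intermediate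
17 | 3-{(2S,3R)-2-[4-(benzyloxy)-3-methoxyphenyl]-3-(hydroxymethyl)-7-methoxy-2,3-dihydro-1-benzofuran-5-yl}propan-1-ol (not isolated) | COc1cc([C@H]2Oc3c(OC)cc(CCCO)cc3[C@@H]2CO)ccc1OCc1ccccc1 | intermediate
18 | 3-{(2S,3R)-3-(acetoxymethyl)-2-[4-(benzyloxy)-3-methoxyphenyl]-7-methoxy-2,3-dihydro-1-benzofuran-5-yl}propyl acetate | COc1cc([C@H]2Oc3c(OC)cc(CCCOC(C)=O)cc3[C@@H]2COC(C)=O)ccc1OCc1ccccc1 | intermediate
19 | 3-[(2S,3R)-3-(acetoxymethyl)-2-(4-hydroxy-3-methoxyphenyl)-7-methoxy-2,3-dihydro-1-benzofuran-5-yl]propyl acetate (CNP0227018.1) | COc1cc([C@H]2Oc3c(OC)cc(CCCOC(C)=O)cc3[C@@H]2COC(C)=O)ccc1O | target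

**Step count and risks**

Total step count: 11. Longest linear sequence: 11 steps (1 to 19); 4, 7 and 10 are purchased.

Steps most likely to fail:

Step 9. Oxidative addition at the doubly ortho-flanked sulfonate may be slow. Base-induced S–O cleavage, transfer of the triflyl group to the carbinol oxygen, or β-hydride elimination from the palladium alkoxide could then overtake ring closure. Fallback: from 15, Miyaura borylation (PdCl2(dppf), B2pin2, KOAc, dioxane, 90 °C) would exchange the triflate for boron and give the aryl pinacol boronate F1. A Chan–Lam etherification (Cu(OAc)2, pyridine, 4 Å molecular sieves, CH2Cl2, air, rt) would then join O1 to C7a oxidatively, again without touching C2 or C3, and return to 16.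

Step 6. Soft enolisation of the ortho-substituted arylacetyl imide may be incomplete, and retro-aldol equilibration of the α-aryl aldolate during reaction or work-up may erode the syn selectivity. Fallback: from 5, C-acylation of its lithium enolate (LiN(SiMe3)2, THF, −78 °C, then 4-(benzyloxy)-3-methoxybenzoyl chloride) would give the racemic, configurationally labile β-keto ester F2. Noyori–Ikariya transfer hydrogenation under dynamic kinetic resolution (RuCl[(S,S)-TsDPEN](p-cymene), HCO2H/Et3N, rt) should reduce the aryl ketone to the S carbinol. The α-centre should follow by Felkin–Anh control (ring A anti to the incoming hydride), giving the syn hydroxy ester F3. Reduction of both esters (iBu2AlH, CH2Cl2, −78 to 0 °C) returns to triol 14.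

Step 3. Chemoselectivity between C–I and the adjacent C–OTf may be lost, or the zinc enolate may be protonated before transmetalation, leading to over-coupling or hydrodeiodination. Fallback: from 1, O-allylation (allyl bromide, K2CO3, acetone, reflux) would give the allyl ether F4. Aromatic Claisen rearrangement (N,N-diethylaniline, 190 °C) would move the allyl group to the only open ortho carbon, C3a, giving the ortho-allyl phenol F5. Triflation (Tf2O, pyridine, CH2Cl2, 0 °C) would give the allyl triflate F6. Ozonolysis (O3, CH2Cl2, −78 °C; then PPh3) would give the arylacetaldehyde F7. Pinnick oxidation (NaClO2, NaH2PO4, 2-methylbut-2-ene, tBuOH/H2O) returns to acid 6, so that steps 1 to 4 are bypassed.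

**Further compounds**

F1 | step 9 | (1S,2R)-1-[4-(benzyloxy)-3-methoxyphenyl]-3-(tert-butyldimethylsilyloxy)-2-{5-[3-(tert-butyldimethylsilyloxy)propyl]-3-methoxy-2-(4,4,5,5-tetramethyl-1,3,2-dioxaborolan-2-yl)phenyl}propan-1-ol | COc1cc([C@@H](O)[C@H](c2cc(CCCO[Si](C)(C)C(C)(C)C)cc(OC)c2B2OC(C)(C)C(C)(C)O2)CO[Si](C)(C)C(C)(C)C)ccc1OCc1ccccc1
F2 | step 6 | tert-butyl 3-[4-(benzyloxy)-3-methoxyphenyl]-2-[3-methoxy-5-(3-methoxy-3-oxopropyl)-2-(trifluoromethanesulfonyloxy)phenyl]-3-oxopropanoate (racemic) | COc1cc(C(=O)C(c2cc(CCC(=O)OC)cc(OC)c2OS(=O)(=O)C(F)(F)F)C(=O)OC(C)(C)C)ccc1OCc1ccccc1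
F3 | step 6 | tert-butyl (2S,3S)-3-[4-(benzyloxy)-3-methoxyphenyl]-3-hydroxy-2-[3-methoxy-5-(3-methoxy-3-oxopropyl)-2-(trifluoromethanesulfonyloxy)phenyl]propanoate | COc1cc([C@@H](O)[C@H](c2cc(CCC(=O)OC)cc(OC)c2OS(=O)(=O)C(F)(F)F)C(=O)OC(C)(C)C)ccc1OCc1ccccc1
F4 | step 3 | methyl 3-[3-methoxy-4-(prop-2-en-1-yloxy)phenyl]propanoate | COC(=O)CCc1ccc(OCC=C)c(OC)c1
F5 | step 3 | methyl 3-[4-hydroxy-3-methoxy-5-(prop-2-en-1-yl)phenyl]propanoate | COC(=O)CCc1cc(CC=C)c(O)c(OC)c1
F6 | step 3 | methyl 3-[3-methoxy-5-(prop-2-en-1-yl)-4-(trifluoromethanesulfonyloxy)phenyl]propanoate | COC(=O)CCc1cc(CC=C)c(OS(=O)(=O)C(F)(F)F)c(OC)c1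
F7 | step 3 | methyl 3-[3-methoxy-5-(2-oxoethyl)-4-(trifluoromethanesulfonyloxy)phenyl]propanoate | COC(=O)CCc1cc(CC=O)c(OS(=O)(=O)C(F)(F)F)c(OC)c1
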